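Slowness in the fuller flask came first: the violet flask, with 3.00 times the charge of the amber flask, had made 1.95 times its target by 8.1 min, and I set out to put a number on that lag.

| flask | starting material | target | time |
|---|---|---|---|
| amber | 250 mM |  |  |
| red | 150 mM |  |  |
| violet | 750 mM |  |  |
| ochre | 250 mM | 120 mM |  |
| teal | 250 mM |  | 180 min |

- amber run (time / min: [target] / mM): 2.7: 10.0; 8.1: 27.4; 15: 48.5; 25: 70.7; 35: 86.6; 47: 98.4; 60: 105.1
- red run (time / min: [target] / mM): 2.7: 7.8; 8.1: 18.3; 15: 34.0; 25: 47.6; 35: 58.7; 47: 63.2; 60: 66.0
- violet run (time / min: [target] / mM): 2.7: 18.1; 8.1: 53.4; 15: 91.7; 25: 141.9; 35: 181.8; 47: 218.1; 60: 247.1
- ochre run (time / min: [target] / mM): 2.7: 131.4; 8.1: 149.7; 15: 167.1; 25: 189.1; 35: 205.7; 47: 217.0; 60: 222.4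

(scatter of a reading: 0.8 mM)

- Overall: starting material -> target.
- Constant volume, constant temperature.
- What is held in complexes is read along with the free species.
- An order is taken over about fifteen percent of the charge, up and down.

1. how the opening rate goes with [starting material] round the charge of the amber run: the exponent of the rate at two percent of starting material gone to target (one fixed amount of target, the same in the runs compared)
2. target in the teal run at 180 min, as a share of the starting material charged

Before taking the number, I asked which readings it leaned on. The charges are given, so the error sits in the readings. At 8.1 min, one standard deviation on the red reading moved the red-amber order by 0.0856. The same deviation on the violet reading moved the violet-amber order by 0.0136, and on the amber reading by 0.0266. At 2.7 min the amber reading moved it by 0.0728, more than at 8.1 min, so I used the later reading. The red-amber value of 0.790 moved more with one deviation on the red reading than the violet-amber value did with one on the violet reading, so I set it aside. The violet-amber pair gave 0.607, my apparent order n: the logarithm of the ratio of two opening rates over the logarithm of the ratio of their charges, with the target at one early time standing in for each rate. This pair spans 250 mM to 750 mM, so n was my estimate of the order round the amber charge and not a reading of it.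

The teal flask has the charge of the amber flask, so I took its share from the amber reading at 60 min. That reading stood at 42.0% of the charge, and the last interval of the amber flask still added 6.70 mM, so I committed to a share above that reading.

The forecast gave 0.7 and 45%, calling the opening rates “a saturating curve, with a local order near 0.7 at 250 mM”. Its order was higher than mine.

The order round the amber charge came out at 0.60, and target in the teal flask stood at 42.4% of the charge at 180 min.

    starting material → target (0.06300 min⁻¹)
    2 starting material → side product (0.3420 M⁻¹ min⁻¹)
    starting material → decomposed substrate (0.06060 min⁻¹)
    2 starting material ⇌ idle substrate dimer, settled at all times (26.10 M⁻¹)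

The violet flask ran at 1.9 times the amber rate at one fixed amount of target. Carried to the red flask, n turns the amber rate of 3.7 mM min⁻¹ into 2.70 mM min⁻¹, and the red flask stood at 2.7 mM min⁻¹ with two percent of the amber charge turned.

The readings come from a simulation from invented constants; the scatter is artificial.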